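**Strategy**

Ring C is cut at O1–C2 and C4–C4a. This exposes that C4(=O)–C3–C2, ring B and its 2'-OH (ortho to C1') are together the ring-opened lactone of the pyranocoumarin xanthyletin, and that ring A is a 2-prenylresorcinol metalated ortho to one oxygen. In the key step the aryllithium from 4-bromo-2-prenylresorcinol opens the lactone by acyl substitution (C4–C4a), releasing the 2'-OH and a Z-2'-hydroxychalcone, which a cinchona thiourea closes in the same flask by oxa-Michael addition (O1–C2), setting C2 as S. The precursors are thus a bromoresorcinol and a commercial coumarin; the target is their 1:1 adduct, with no protecting group left to remove.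

Key step: step 5

Assumption 1: xanthyletin is taken as a purchasable natural coumarin.
Assumption 2: asymmetric induction by the cinchona thiourea is taken by analogy with E-configured 2'-hydroxychalcones; the quinine- or quinidine-derived pseudoenantiomer is chosen so that the 2S series is formed, with the sense checked in the first run.

**Route**

Step 1
Reactants: 1 resorcinol
Product: 2 1,3-bis(methoxymethoxy)benzene
Conditions: NaH (2.2 equiv), DMF, 0 °C; MOMCl (2.2 equiv), 0 °C to rt
Reagents that add atoms: chloromethyl methyl ether (MOMCl), COCCl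
Why: Williamson-type O-alkylation of the bis-phenoxide installs two methoxymethyl ethers that serve as directing groups for the two metalations that follow.

Step 2
Reactants: 2 1,3-bis(methoxymethoxy)benzene, 3 prenyl bromide
Product: 5 1,3-bis(methoxymethoxy)-2-(3-methylbut-2-en-1-yl)benzene, via 2-lithio arene 4 (not isolated)
Conditions: n-BuLi, THF, 0 °C to rt; 3, −78 °C to rt
Reagents that add atoms: none
Why: Directed ortho-metalation should remove the proton between the two OMOM groups (most acidic, doubly coordinated), and the aryllithium should be alkylated by SN2 attack at the primary carbon of prenyl bromide.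

Step 3
Reactants: 5 1,3-bis(methoxymethoxy)-2-(3-methylbut-2-en-1-yl)benzene
Product: 7 1-bromo-2,4-bis(methoxymethoxy)-3-(3-methylbut-2-en-1-yl)benzene, via 4-lithio arene 6 (not isolated)
Conditions: n-BuLi, TMEDA, THF, −20 to 0 °C; BrCH2CH2Br, −78 °C to rt
Reagents that add atoms: 1,2-dibromoethane, BrCCBr
Why: A second directed ortho-metalation at the only remaining ring position next to an OMOM group, followed by bromophilic quench, places bromine on the ring by a carbanion route that leaves the prenyl alkene untouched.

Step 4
Reactants: 7 1-bromo-2,4-bis(methoxymethoxy)-3-(3-methylbut-2-en-1-yl)benzene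
Product: 8 4-bromo-2-(3-methylbut-2-en-1-yl)benzene-1,3-diol
Conditions: HCl (1.25 M in MeOH), rt
Reagents that add atoms: none
Why: Acid-catalysed transacetalisation in methanol should cleave both aryl methoxymethyl ethers, with dilute acid at rt chosen so that the trisubstituted alkene is not protonated.

Step 5
Reactants: 8 4-bromo-2-(3-methylbut-2-en-1-yl)benzene-1,3-diol, 9 xanthyletin
Product: 13 (2S)-7-hydroxy-2-(7-hydroxy-2,2-dimethyl-2H-chromen-6-yl)-8-(3-methylbut-2-en-1-yl)-2,3-dihydro-4H-chromen-4-one (CNP0279510.1), via aryllithium 10 (not isolated), via trilithium chalconate 11 (not isolated), via Z-chalcone 12 (not isolated)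
Conditions: 8, n-BuLi (2.0 equiv), THF, −78 °C; t-BuLi (2.0 equiv), −78 °C; 9, −78 to −20 °C; AcOH (3.0 equiv), −78 °C; solvent exchange to toluene below 0 °C; N-[3,5-bis(trifluoromethyl)phenyl]thiourea of 9-amino-9-deoxy-epi-quinine or 9-amino-9-deoxy-epi-quinidine (20 mol%, the pseudoenantiomer that gives the 2S product), toluene, 0 °C
Reagents that add atoms: none
Why: Bromine–lithium exchange on the dilithium phenoxide gives aryllithium 10, whose carbanion adds 1,2 to the lactone carbonyl of 9 (bond C4–C4a); collapse of the tetrahedral alkoxide expels the ring B phenoxide, so the coumarin is unzipped to the Z-enone 11, and AcOH gives 12 in equilibrium with its 2H-chromen-2-ol hemiketal. The closest known reactions are the addition of aryllithiums to coumarins (the entry to 2-aryl-2H-chromen-2-ols and flavylium salts) and the cinchona-thiourea-catalysed oxa-Michael cyclisation of 2'-hydroxychalcones to flavanones. Ring C closes by 6-endo-trig oxa-Michael addition of the chelated ring A 2'-OH to the β-carbon of the enone (bond O1–C2). C2 is the only new stereocenter and is controlled by the catalyst: the quinuclidine nitrogen activates the phenol while the thiourea binds the enone carbonyl, so that one enantiotopic face of the β-carbon is presented to O1 (2S intended). The step needs mono-addition at C=O over conjugate or double addition, which is secured by the hard aryllithium and by the ketone emerging as a 2,4-dioxidoaryl ketone (a doubly vinylogous lithium carboxylate) that resists a second attack; the regiochemistry on ring A is fixed by the bromine, which in the symmetric 2-prenylresorcinol core can only lead to the 7-hydroxy-8-prenyl pattern. Only the ring A 2'-OH can reach the β-carbon, whereas the ring B phenol can add only reversibly to the carbonyl, so the hemiketal and both enone geometries should drain into the flavanone.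

**Compound list**

1 | resorcinol (benzene-1,3-diol) | Oc1cccc(O)c1 | starting material
2 | 1,3-bis(methoxymethoxy)benzene | COCOc1cccc(OCOC)c1 | intermediate
3 | prenyl bromide (1-bromo-3-methylbut-2-ene) | CC(C)=CCBr | starting material
4 | [2,6-bis(methoxymethoxy)phenyl]lithium | COCOc1cccc(OCOC)c1[Li] | intermediate
5 | 1,3-bis(methoxymethoxy)-2-(3-methylbut-2-en-1-yl)benzene | COCOc1cccc(OCOC)c1CC=C(C)C | intermediate
6 | [2,4-bis(methoxymethoxy)-3-(3-methylbut-2-en-1-yl)phenyl]lithium | COCOc1ccc([Li])c(OCOC)c1CC=C(C)C | intermediate
7 | 1-bromo-2,4-bis(methoxymethoxy)-3-(3-methylbut-2-en-1-yl)benzene | COCOc1ccc(Br)c(OCOC)c1CC=C(C)C | intermediate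
8 | 4-bromo-2-(3-methylbut-2-en-1-yl)benzene-1,3-diol | CC(C)=CCc1c(O)ccc(Br)c1O | intermediate
9 | xanthyletin (8,8-dimethyl-2H,8H-pyrano[3,2-g]chromen-2-one) | CC1(C)C=Cc2cc3ccc(=O)oc3cc2O1 | starting material
10 | [2,4-bis(lithiooxy)-3-(3-methylbut-2-en-1-yl)phenyl]lithium | CC(C)=CCc1c(O[Li])ccc([Li])c1O[Li] | intermediate
11 | trilithium salt of 12 (lithium on both ring A oxygens and on the ring B oxygen) | CC(C)=CCc1c(O[Li])ccc(C(=O)/C=C\c2cc3C=CC(C)(C)Oc3cc2O[Li])c1O[Li] | intermediate
12 | (Z)-1-[2,4-dihydroxy-3-(3-methylbut-2-en-1-yl)phenyl]-3-(7-hydroxy-2,2-dimethyl-2H-chromen-6-yl)prop-2-en-1-one | CC(C)=CCc1c(O)ccc(C(=O)/C=C\c2cc3C=CC(C)(C)Oc3cc2O)c1O | intermediate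
13 | (2S)-7-hydroxy-2-(7-hydroxy-2,2-dimethyl-2H-chromen-6-yl)-8-(3-methylbut-2-en-1-yl)-2,3-dihydro-4H-chromen-4-one (CNP0279510.1) | CC(C)=CCc1c(O)ccc2c1O[C@H](c1cc3c(cc1O)OC(C)(C)C=C3)CC2=O | target

**Step count and risks**

Total step count: 5. Longest linear sequence: 5 steps (1 → 2 → 5 → 7 → 8 → 13); xanthyletin 9 enters in step 5.

Steps most likely to fail:

1. Step 5 (key step). What may go wrong: poor facial selectivity in the closure of ring C, because the enone is Z-configured and carries a free ring B phenol, and erosion of enantiomeric purity through reversible retro-oxa-Michael opening. The fallback replaces asymmetric catalysis by resolution. It sets out from 12: after the AcOH quench, crude 12 would be closed without chiral catalyst (NaOAc, EtOH, rt) to the racemic flavanone (2RS)-7-hydroxy-2-(7-hydroxy-2,2-dimethyl-2H-chromen-6-yl)-8-(3-methylbut-2-en-1-yl)-2,3-dihydro-4H-chromen-4-one F1. Preparative HPLC on silica-bound amylose tris(3,5-dimethylphenylcarbamate) should then separate the enantiomers; the 2S enantiomer is 13, where the route is rejoined. The 2R antipode should be recyclable to F1 by the same base-mediated ring opening and reclosure.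

2. Step 3. What may go wrong: competing lateral lithiation at the benzylic and allylic CH2 of the prenyl group, which is flanked by both OMOM groups, instead of ring metalation. The fallback reverses the order of bromination and prenylation. It sets out from 2: N-bromosuccinimide in MeCN at 0 °C should brominate the ring para to one OMOM group, with no alkene yet present, to give 1-bromo-2,4-bis(methoxymethoxy)benzene F2. Lithium 2,2,6,6-tetramethylpiperidide in THF at −78 °C should then remove the proton between the two OMOM groups without touching the C–Br bond, giving [3-bromo-2,6-bis(methoxymethoxy)phenyl]lithium F3, which is alkylated with 3 to give 7, where the route is rejoined.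

3. Step 4. What may go wrong: acid-promoted cyclisation of the prenyl chain onto the freed neighbouring phenol (2,2-dimethylchroman formation) or addition of HCl across the alkene during acetal cleavage. The fallback changes the protecting group to the far more acid-labile 1-ethoxyethyl ether. It sets out from 1: ethyl vinyl ether and pyridinium p-toluenesulfonate (cat.) in CH2Cl2 should give 1,3-bis(1-ethoxyethoxy)benzene F4 (mixture of diastereomers at the acetal carbons, of no consequence). n-BuLi in THF should give [2,6-bis(1-ethoxyethoxy)phenyl]lithium F5, which is alkylated with 3 to 1,3-bis(1-ethoxyethoxy)-2-(3-methylbut-2-en-1-yl)benzene F6. n-BuLi and TMEDA should give [2,4-bis(1-ethoxyethoxy)-3-(3-methylbut-2-en-1-yl)phenyl]lithium F7, which is quenched with 1,2-dibromoethane to 1-bromo-2,4-bis(1-ethoxyethoxy)-3-(3-methylbut-2-en-1-yl)benzene F8. Pyridinium p-toluenesulfonate (cat.) in MeOH at rt should then release 8, where the route is rejoined, under conditions too mild to protonate the alkene.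

**Further compounds**

F1 | step 5 | (2RS)-7-hydroxy-2-(7-hydroxy-2,2-dimethyl-2H-chromen-6-yl)-8-(3-methylbut-2-en-1-yl)-2,3-dihydro-4H-chromen-4-one (racemate) | CC(C)=CCc1c(O)ccc2c1OC(c1cc3c(cc1O)OC(C)(C)C=C3)CC2=O
F2 | step 3 | 1-bromo-2,4-bis(methoxymethoxy)benzene | COCOc1ccc(Br)c(OCOC)c1
F3 | step 3 | [3-bromo-2,6-bis(methoxymethoxy)phenyl]lithium | COCOc1ccc(Br)c(OCOC)c1[Li]
F4 | step 4 | 1,3-bis(1-ethoxyethoxy)benzene (acetal carbons unspecified) | CCOC(C)Oc1cccc(OC(C)OCC)c1
F5 | step 4 | [2,6-bis(1-ethoxyethoxy)phenyl]lithium (acetal carbons unspecified) | CCOC(C)Oc1cccc(OC(C)OCC)c1[Li]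
F6 | step 4 | 1,3-bis(1-ethoxyethoxy)-2-(3-methylbut-2-en-1-yl)benzene (acetal carbons unspecified) | CCOC(C)Oc1cccc(OC(C)OCC)c1CC=C(C)C
F7 | step 4 | [2,4-bis(1-ethoxyethoxy)-3-(3-methylbut-2-en-1-yl)phenyl]lithium (acetal carbons unspecified) | CCOC(C)Oc1ccc([Li])c(OC(C)OCC)c1CC=C(C)C
F8 | step 4 | 1-bromo-2,4-bis(1-ethoxyethoxy)-3-(3-methylbut-2-en-1-yl)benzene (acetal carbons unspecified) | CCOC(C)Oc1ccc(Br)c(OC(C)OCC)c1CC=C(C)C
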